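**Retrosynthetic overview** (labdane numbering)

- The plan rests on ring B (C5–C10), which divides into three bought pieces. C5 and C10 are the carbonyl carbon and the only enolisable α-carbon of 2,2,6-trimethylcyclohexanone (ring A; the quaternary C4 blocks the other side). C9 is the aldehyde carbon of a chain cut from (S)-citronellol (C11–C16, C13 bought). C6–C7–C8 and the carboxyl carbon C17 come from methyl acetoacetate.
- Disconnections, backwards: the O15 acetate and C17 acid come from the hydroxy methyl ester. C7=C8 comes from the C7 ketone through its enol triflate, and 5α-H from hydrogenation of C5=C6. Ring B is opened at C5=C6 (aldol condensation through the acetoacetate γ-carbon C6) and at C9–C10 (Mukaiyama–Michael addition). The acceptor alkene C8=C9 comes from a Knoevenagel condensation.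
- Ring order: ring A is purchased. Ring B is the only ring made; it is closed in one flask in step 5, which also sets C9 and C10. C5 follows in step 6.

Key step: step 5

Assumption: the sense of induction of the Cu(OTf)2 complex of (S,S)-t-Bu-box, 2,2'-(propane-2,2-diyl)bis[(4S)-4-tert-butyl-4,5-dihydro-1,3-oxazole], is taken from the square-planar chelate model; if the other face of C9 reacts, the equally available (R,R) ligand is used and nothing else changes.

**Step 1**
Reactants: 1 2,2,6-trimethylcyclohexanone (racemic)
Product: 2 trimethyl[(2,6,6-trimethylcyclohex-1-en-1-yl)oxy]silane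
Conditions: LiN(i-Pr)2, THF, −78 → 0 °C; Me3SiCl, → rt
Reagents that add atoms: chlorotrimethylsilane, C[Si](C)(C)Cl
Why: Silyl enol ether formation by enolate O-silylation; only one α-carbon of 1 (the future C10) carries hydrogen, so a single tetrasubstituted enol silane can form and the stereocentre of racemic 1 is erased.

**Step 2**
Reactants: 3 (S)-citronellol
Product: 4 (S)-citronellyl benzyl ether
Conditions: NaH, BnBr, n-Bu4NI (cat.), THF, 0 °C → rt
Reagents that add atoms: benzyl bromide, BrCc1ccccc1
Why: Williamson ether synthesis; benzyl is chosen because it withstands the strong base and the acid of step 5 and is removed without an extra operation in the hydrogenation of step 6, and C13 is not touched.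

**Step 3**
Reactants: 4 (S)-citronellyl benzyl ether
Product: 5 (4S)-6-(benzyloxy)-4-methylhexanal
Conditions: O3, CH2Cl2, −78 °C (Sudan Red 7B end point); Me2S, → rt
Reagents that add atoms: ozone, [O-][O+]=O
Why: Ozonolysis with reductive work-up; the electron-rich trisubstituted alkene reacts far faster than the benzyl ether, and the new aldehyde carbon is the future C9.

**Step 4**
Reactants: 5 (4S)-6-(benzyloxy)-4-methylhexanal; 6 methyl acetoacetate
Product: 7 methyl (2Z,6S)-2-acetyl-8-(benzyloxy)-6-methyloct-2-enoate
Conditions: piperidine (cat.), AcOH (cat.), 4 Å MS, CH2Cl2, 0 °C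
Reagents that add atoms: none
Why: Knoevenagel condensation through the iminium ion of 5; low temperature, one equivalent of 6 and sieves should hold back a second addition of 6 and deconjugation, and the Z isomer (chain cis to the ester) should prevail and is carried on.

**Step 5**
Reactants: 2 trimethyl[(2,6,6-trimethylcyclohex-1-en-1-yl)oxy]silane; 7 methyl (2Z,6S)-2-acetyl-8-(benzyloxy)-6-methyloct-2-enoate
Product: 10 methyl (8S,9S,10R,13S)-15-(benzyloxy)-7-oxolabd-5-en-17-oate, via seco-diketone Michael adduct 8 (not isolated), via ring B ketol 9 (not isolated)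
Conditions: (i) 2 (1.5 equiv), Cu(OTf)2 (10 mol %), (S,S)-t-Bu-box (11 mol %), (CF3)2CHOH (1.2 equiv), CH2Cl2–PhMe, −78 → −20 °C; (ii) volatiles removed in the flask, THF, LiN(i-Pr)2 (2.6 equiv), −78 → 0 °C; (iii) MeSO3H (6 equiv), PhMe, 0 → 60 °C
Reagents that add atoms: none
Why: Proposed new method: Cu(OTf)2–(S,S)-t-Bu-box binds both carbonyl oxygens of 7 and the enol silane 2 attacks C9 through C10, its only nucleophilic carbon because C4 is quaternary, while (CF3)2CHOH takes over the silyl group and frees diketone 8; the closest known reaction type is the copper–bis(oxazoline)-catalysed Mukaiyama–Michael addition of silyl ketene acetals to alkylidene malonates, which has not been shown for a tetrasubstituted ketone enol silane that builds a quaternary carbon next to a tertiary one. An amine or hydroxide would only remove the acidic C8–H (and hydroxide would saponify and decarboxylate the keto ester), leaving C6 inert, so two equivalents of LiN(i-Pr)2 make the acetoacetate 1,3-dianion, which is permissible because the C5 ketone sits between the quaternary C4 and C10 and cannot enolise. Ring B closes by 6-(enolendo)-exo-trig aldol attack of C6 on C5 (the enolate bond C6=C7 lies inside the new ring, and attack through C8 would need a four-membered ring), and MeSO3H then dehydrates ketol 9, which has hydrogen only on C6 next to the carbinol carbon, so that only C5=C6 can form. C9 is set by the ligand: in the square-planar chelate the donor lies over the carbonyl arm cis to H9, and the tert-butyl group beside that arm leaves one face of C9 open. C10 is set relative to C9 by a compact synclinal approach in which the silyloxy carbon C5 stays close to the copper-bound dicarbonyl unit, H9 lies over ring A and the chain points into the empty sector between C1 and the C10 methyl, which puts chain and methyl cis on ring B; an antiperiplanar open approach would lead to the C9 epimer, so this diastereoselection together with the face selection at C9 is what the step needs, and the bulk of ring A with its C4 gem-dimethyl group is what should secure it. C8 stays epimerisable and should settle with the ester equatorial, and C13 is too remote to help or to harm.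

**Step 6**
Reactants: 10 methyl (8S,9S,10R,13S)-15-(benzyloxy)-7-oxolabd-5-en-17-oate
Product: 11 methyl (5S,8S,9S,10R,13S)-15-hydroxy-7-oxolabdan-17-oate
Conditions: H2 (4 atm), 10% Pd/C, EtOH–EtOAc, rt
Reagents that add atoms: none
Why: Heterogeneous catalytic hydrogenation with concurrent benzyl hydrogenolysis; the β face of C5=C6 is screened by the axial C10 methyl and the 4β-methyl, so hydrogen should arrive from the α face and give 5α-H (trans-decalin), while C8 equilibrates to the equatorial ester by enolisation.

**Step 7**
Reactants: 11 methyl (5S,8S,9S,10R,13S)-15-hydroxy-7-oxolabdan-17-oate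
Product: 12 methyl (5S,9R,10S,13S)-15-hydroxy-7-(trifluoromethylsulfonyloxy)labd-7-en-17-oate
Conditions: NaH (1.0 equiv), THF, 0 °C; PhNTf2, 0 °C → rt
Reagents that add atoms: N-phenylbis(trifluoromethanesulfonimide), O=S(=O)(N(c1ccccc1)S(=O)(=O)C(F)(F)F)C(F)(F)F
Why: Enol triflate formation by O-sulfonylation of the stabilised keto ester enolate, which can only place the alkene at C7=C8; one equivalent of base leaves the much less acidic C15 alcohol neutral and inert to PhNTf2.

**Step 8**
Reactants: 12 methyl (5S,9R,10S,13S)-15-hydroxy-7-(trifluoromethylsulfonyloxy)labd-7-en-17-oate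
Product: 13 methyl (5S,9R,10S,13S)-15-hydroxylabd-7-en-17-oate
Conditions: Pd(OAc)2 (5 mol %), PPh3 (10 mol %), HCO2H, Et3N, DMF, 60 °C
Reagents that add atoms: none
Why: Palladium-catalysed formate reduction of a vinyl triflate; zerovalent palladium formed in situ inserts into the C7–O bond, formate loses CO2 to give the palladium hydride, and reductive elimination puts H on C7 without moving the alkene or touching C9.

**Step 9**
Reactants: 13 methyl (5S,9R,10S,13S)-15-hydroxylabd-7-en-17-oate
Product: 14 (5S,9R,10S,13S)-15-hydroxylabd-7-en-17-oic acid
Conditions: LiOH, THF–MeOH–H2O, 50 °C; then 1 M HCl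
Reagents that add atoms: lithium hydroxide, [Li+].[OH-]
Why: Saponification by acyl–oxygen cleavage; C9–H hangs on the α-carbon of the enoate and is not acidic, and any γ-deprotonation at C6 is reversible and returns to the conjugated C7=C8 isomer, so no stereocentre is at risk.

**Step 10**
Reactants: 14 (5S,9R,10S,13S)-15-hydroxylabd-7-en-17-oic acid
Product: 15 (5S,9R,10S,13S)-15-acetoxylabd-7-en-17-oic acid (target)
Conditions: Ac2O, pyridine, DMAP (cat.), CH2Cl2, 0 °C → rt; aqueous NaHCO3, then acidification
Reagents that add atoms: acetic anhydride, CC(=O)OC(C)=O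
Why: Nucleophile-catalysed acetylation of the primary C15 alcohol; any mixed anhydride at C17 is hydrolysed back to the acid in the aqueous work-up and no stereocentre is touched.

**Compound list**

1 | 2,2,6-trimethylcyclohexanone (racemic) | CC1CCCC(C)(C)C1=O | starting material
2 | trimethyl[(2,6,6-trimethylcyclohex-1-en-1-yl)oxy]silane | CC1=C(O[Si](C)(C)C)C(C)(C)CCC1 | intermediate
3 | (S)-citronellol | OCC[C@@H](C)CCC=C(C)C | starting material
4 | (S)-citronellyl benzyl ether | c1ccccc1COCC[C@@H](C)CCC=C(C)C | intermediate
5 | (4S)-6-(benzyloxy)-4-methylhexanal | c1ccccc1COCC[C@@H](C)CCC=O | intermediate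
6 | methyl acetoacetate | CC(=O)CC(=O)OC | starting material
7 | methyl (2Z,6S)-2-acetyl-8-(benzyloxy)-6-methyloct-2-enoate | c1ccccc1COCC[C@@H](C)CC/C=C(/C(C)=O)C(=O)OC | intermediate
8 | methyl (3S,6S)-2-acetyl-8-(benzyloxy)-6-methyl-3-[(1R)-1,3,3-trimethyl-2-oxocyclohexyl]octanoate (C8 epimers; not isolated) | c1ccccc1COCC[C@@H](C)CC[C@@H](C(C(C)=O)C(=O)OC)[C@@]1(C)CCCC(C)(C)C1=O | intermediate
9 | methyl 15-(benzyloxy)-5-hydroxy-7-oxolabdan-17-oate, formed as its dilithium salt (C9, C10, C13 as in 10; C5 and C8 not defined; not isolated) | c1ccccc1COCC[C@@H](C)CC[C@H]1C(C(=O)OC)C(=O)CC2(O)C(C)(C)CCC[C@]12C | intermediate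
10 | methyl (8S,9S,10R,13S)-15-(benzyloxy)-7-oxolabd-5-en-17-oate (9β-chain, 10β-methyl, 8α-ester) | c1ccccc1COCC[C@@H](C)CC[C@H]1[C@H](C(=O)OC)C(=O)C=C2C(C)(C)CCC[C@]12C | intermediate
11 | methyl (5S,8S,9S,10R,13S)-15-hydroxy-7-oxolabdan-17-oate (5α-H) | OCC[C@@H](C)CC[C@H]1[C@H](C(=O)OC)C(=O)C[C@H]2C(C)(C)CCC[C@]12C | intermediate
12 | methyl (5S,9R,10S,13S)-15-hydroxy-7-(trifluoromethylsulfonyloxy)labd-7-en-17-oate | OCC[C@@H](C)CC[C@H]1C(C(=O)OC)=C(OS(=O)(=O)C(F)(F)F)C[C@H]2C(C)(C)CCC[C@]12C | intermediate
13 | methyl (5S,9R,10S,13S)-15-hydroxylabd-7-en-17-oate | OCC[C@@H](C)CC[C@H]1C(C(=O)OC)=CC[C@H]2C(C)(C)CCC[C@]12C | intermediate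
14 | (5S,9R,10S,13S)-15-hydroxylabd-7-en-17-oic acid | OCC[C@@H](C)CC[C@H]1C(C(=O)O)=CC[C@H]2C(C)(C)CCC[C@]12C | intermediate
15 | (5S,9R,10S,13S)-15-acetoxylabd-7-en-17-oic acid | CC(=O)OCC[C@@H](C)CC[C@H]1C(C(=O)O)=CC[C@H]2C(C)(C)CCC[C@]12C | target

**Step count**

Total step count: 10. Longest linear sequence: 9 (steps 2–10, from 3).

**Steps most likely to fail**

**1. Step 5.**
- What may go wrong in the addition: the crowded enol silane may add too slowly to the mild chiral complex. Protodesilylation or a silyl-cation-catalysed, unselective background addition could then take over.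
- What may go wrong in the selectivity: the relative topicity may leak to the antiperiplanar mode.
- What may go wrong in the closure: the ketol may revert by retro-aldol cleavage before it loses water.
- Fallback (known chemistry): it sets out from 2 and 7 and comes back at 10. It gives up catalyst control and the one-flask format.
  - Stoichiometric TiCl4 in CH2Cl2 at −78 °C promotes the ordinary Mukaiyama–Michael addition. Aqueous work-up should give the isolated diketone stereoisomer mixture F1.
  - On purified material the ring is closed with LiN(i-Pr)2 and dehydrated with MeSO3H. This should give the enone stereoisomer mixture F2.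
  - Because C13 is fixed, all components of F2 are diastereomers. The C9/C10 relative isomers are parted by column chromatography and the pair with mirror-image bicycles by preparative HPLC, which delivers 10 at the price of material.

**2. Step 6.**
- What may go wrong: hydrogen uptake may be slow at C5=C6, which is flanked by the quaternary C4 and C10. Some hydrogen may also be delivered to the β face, giving the cis ring fusion.
- Fallback: it sets out from 10 and comes back at 11.
  - An electron-transfer conjugate reduction with SmI2 (THF–HMPA, t-BuOH, 0 °C) does not need the alkene to reach a metal surface. It protonates C5 axially, as in dissolving-metal reductions of octalones.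
  - It should give methyl (5S,8S,9S,10R,13S)-15-(benzyloxy)-7-oxolabdan-17-oate F3.
  - Hydrogenolysis of the benzyl ether (H2, Pd/C, EtOAc) then gives 11.

**3. Step 7.**
- What may go wrong: O-sulfonylation of the hindered, stabilised enolate may be sluggish, and the free C15 hydroxyl may compete.
- Fallback: it sets out from 11 and comes back at 14, replacing triflate reduction by β-elimination.
  - NaBH4 in MeOH at 0 °C should give methyl 7,15-dihydroxylabdan-17-oate F4.
  - Ac2O, pyridine and DMAP should give methyl 7,15-diacetoxylabdan-17-oate F5.
  - DBU in PhMe at 80 °C removes the C7 acetate by E1cB elimination across C7–C8. This should give methyl 15-acetoxylabd-7-en-17-oate F6.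
  - LiOH under the conditions of step 9 cleaves both esters and gives 14.

**Further compounds**

F1 | step 5 | diketone stereoisomer mixture (8 and its C9/C10 isomers, 13S) | c1ccccc1COCC[C@@H](C)CCC(C(C(C)=O)C(=O)OC)C1(C)CCCC(C)(C)C1=O
F2 | step 5 | enone stereoisomer mixture (10 and its C9/C10 isomers, 13S) | c1ccccc1COCC[C@@H](C)CCC1C(C(=O)OC)C(=O)C=C2C(C)(C)CCCC12C
F3 | step 6 | methyl (5S,8S,9S,10R,13S)-15-(benzyloxy)-7-oxolabdan-17-oate | c1ccccc1COCC[C@@H](C)CC[C@H]1[C@H](C(=O)OC)C(=O)C[C@H]2C(C)(C)CCC[C@]12C
F4 | step 7 | methyl 7,15-dihydroxylabdan-17-oate (C7 epimers) | OCC[C@@H](C)CC[C@H]1[C@H](C(=O)OC)C(O)C[C@H]2C(C)(C)CCC[C@]12C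
F5 | step 7 | methyl 7,15-diacetoxylabdan-17-oate (C7 epimers) | CC(=O)OCC[C@@H](C)CC[C@H]1[C@H](C(=O)OC)C(OC(C)=O)C[C@H]2C(C)(C)CCC[C@]12C
F6 | step 7 | methyl 15-acetoxylabd-7-en-17-oate | CC(=O)OCC[C@@H](C)CC[C@H]1C(C(=O)OC)=CC[C@H]2C(C)(C)CCC[C@]12C
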